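**Strategy**

Everything rests on disconnecting the ketone carbonyl carbon from C5 of the hexasubstituted benzene ring. The key step exploits the C4 hydroxyl, the phenol oxygen ortho to C5: it first holds the (1R,6R)-cyclohexenecarboxylic acid as an aryl ester, and iodine–lithium exchange at C5 then triggers an anionic Fries 1,3 O→C acyl shift. In one operation the hindered aryl–acyl bond forms at the only possible carbon, the C4 phenol of the target is released and no protecting group is needed. The precursor is an iodoaryl ester that contains no ketone. The acid arises from a copper–bis(oxazoline)-catalysed Diels–Alder reaction of myrcene with an α'-hydroxy enone as cinnamate surrogate.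

Key step: step 9

Remarks and assumptions:
- Numbering: benzene ring C1 = carbon bearing CO2Me, C2 OH, C3 CH3, C4 OH, C5 acyl, C6 OCH3. Cyclohexene C1' = carbon bearing the carbonyl, C6' = carbon bearing phenyl.
- Assumption: the α'-hydroxy enone binds Cu(II) in the same square-planar, s-cis two-point chelate as an N-enoyl oxazolidinone, so the (S,S)-ligand exposes the Cα-re face. Should the sense prove opposite, the (R,R)-ligand, also commercial, would be used without changing the route.
- Compounds 1, 6, 7, 9 and the ligand are taken as commercial.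

**Route**

Step 1
Reactants: 1 2-methylbenzene-1,3,5-triol (methylphloroglucinol)
Product: 2 5-methoxy-2-methylbenzene-1,3-diol
Conditions: HCl (g) in dry MeOH, rt, stopped at the mono-ether
Reagents that add atoms: methanol, CO
Why: Acid-catalysed etherification of a phloroglucinol through its keto tautomer; the C5 oxygen is the only one not flanked by the C-methyl group, so methanol should add there first.

Step 2
Reactants: 2 5-methoxy-2-methylbenzene-1,3-diol
Product: 3 2,4-dihydroxy-6-methoxy-3-methylbenzoic acid
Conditions: KHCO3, CO2 (1 atm), glycerol, 120 °C; then cold 2 M HCl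
Reagents that add atoms: carbon dioxide, O=C=O
Why: Kolbe–Schmitt carboxylation of an electron-rich resorcinol; the two free ring positions are equivalent by symmetry, each between OH and OMe, so only one acid can form.

Step 3
Reactants: 3 2,4-dihydroxy-6-methoxy-3-methylbenzoic acid
Product: 4 methyl 2,4-dihydroxy-6-methoxy-3-methylbenzoate
Conditions: MeI (1.1 equiv), NaHCO3, DMF, rt
Reagents that add atoms: iodomethane, CI
Why: SN2 O-alkylation of the carboxylate; bicarbonate ionises the acid but not the phenols to a useful extent, so only the ester should form.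

Step 4
Reactants: 4 methyl 2,4-dihydroxy-6-methoxy-3-methylbenzoate
Product: 5 methyl 2,4-dihydroxy-5-iodo-6-methoxy-3-methylbenzoate
Conditions: NIS (1.05 equiv), MeCN, 0 °C, dark
Reagents that add atoms: N-iodosuccinimide, O=C1CCC(=O)N1I
Why: Electrophilic aromatic iodination at C5, the only unsubstituted ring carbon (para to the C2 OH, ortho to C4 OH and C6 OMe); it is done before any alkene is present.

Step 5
Reactants: 6 benzaldehyde, 7 3-hydroxy-3-methylbutan-2-one
Product: 8 (E)-4-hydroxy-4-methyl-1-phenylpent-1-en-3-one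
Conditions: LiOH·H2O, MeOH/H2O, rt → 60 °C
Reagents that add atoms: none
Why: Claisen–Schmidt aldol condensation at the only enolisable position (the methyl ketone); E1cB dehydration should give the conjugated (E)-enone.

Step 6
Reactants: 8 (E)-4-hydroxy-4-methyl-1-phenylpent-1-en-3-one, 9 myrcene
Product: 10 2-hydroxy-2-methyl-1-[(1R,6R)-4-(4-methylpent-3-en-1-yl)-6-phenylcyclohex-3-en-1-yl]propan-1-one
Conditions: [Cu((S,S)-t-Bu-box)](SbF6)2 (10 mol %), myrcene (4 equiv), CH2Cl2, 0 °C → rt
Reagents that add atoms: none
Why: Lewis acid-catalysed asymmetric Diels–Alder reaction: the ketol chelates square-planar Cu(II) through C=O and OH with the enone s-cis, the ligand tert-butyl group covers the Cα-si face so that myrcene adds to the Cα-re face and sets C1' as R, the (E)-geometry is carried over suprafacially so C6' follows as R (trans), and bonding of the methylidene terminus on the substituted diene carbon to the enone β-carbon gives the 1,4 ("para") placement of the side chain.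

Step 7
Reactants: 10 ketol adduct
Product: 11 (1R,6R)-4-(4-methylpent-3-en-1-yl)-6-phenylcyclohex-3-ene-1-carboxylic acid
Conditions: NaIO4 (3 equiv), MeOH/H2O 2:1, rt
Reagents that add atoms: water, O
Why: Periodate cleavage of the α-hydroxy ketone through its hydrate releases the acid and acetone; isolated alkenes are inert to periodate and the non-basic medium leaves C1' untouched.

Step 8
Reactants: 5 methyl 2,4-dihydroxy-5-iodo-6-methoxy-3-methylbenzoate, 11 (1R,6R)-acid
Product: 12 methyl 2-hydroxy-5-iodo-6-methoxy-3-methyl-4-{[(1R,6R)-4-(4-methylpent-3-en-1-yl)-6-phenylcyclohex-3-ene-1-carbonyl]oxy}benzoate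
Conditions: DCC (1.2 equiv), DMAP (0.2 equiv), CH2Cl2, 0 °C → rt
Reagents that add atoms: none
Why: Steglich esterification at the C4 OH, the more acidic and non-chelated phenol; the C2 OH is locked in a hydrogen bond to the ester carbonyl and flanked by CH3 and CO2Me.

Step 9
Reactants: 12 iodoaryl ester
Product: 15 methyl 2,4-dihydroxy-6-methoxy-3-methyl-5-[(1R,6R)-4-(4-methylpent-3-en-1-yl)-6-phenylcyclohex-3-ene-1-carbonyl]benzoate (CNP0257108.1), via sodium phenoxide 13 (not isolated), via C5 aryllithium 14 (not isolated)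
Conditions: NaH (1.1 equiv), THF, 0 °C; t-BuLi (2.1 equiv), −100 → −78 °C; then cold 1 M HCl
Reagents that add atoms: none
Why: Iodine–lithium exchange, far faster at −100 °C than carbonyl addition or enolisation, places a carbanion on C5 between the C4 acyloxy and C6 methoxy oxygens; it attacks the neighbouring ester carbonyl and the tetrahedral alkoxide collapses by expelling the C4 phenoxide, so the acyl group moves from O4 to C5 (1,3 O→C shift). The closest known reaction type is the anionic Fries rearrangement of o-haloaryl esters triggered by halogen–metal exchange. No ring is closed in the product; the only cyclic species is the transient four-membered C5–C(O)–O–C4 tetrahedral intermediate, reached by a 4-exo-trig attack. No new stereocentre forms: the acyl carbon migrates with C1' and C6' untouched, and any epimerisation at C1' would in any case favour the trans diequatorial isomer. The step needs chemoselectivity for exchange over attack on the two ester carbonyls and over E1cB loss of a ketene, and regioselectivity for C5; the first is secured by the iodide, by prior conversion of the C2 phenol into its phenoxide (which also deactivates the methyl ester) and by the intramolecular transfer, the second by the iodine sitting on the only ring carbon that was free.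

**Compound list**

1 | 2-methylbenzene-1,3,5-triol (methylphloroglucinol) | Cc1c(O)cc(O)cc1O | starting material
2 | 5-methoxy-2-methylbenzene-1,3-diol | COc1cc(O)c(C)c(O)c1 | intermediate
3 | 2,4-dihydroxy-6-methoxy-3-methylbenzoic acid | COc1cc(O)c(C)c(O)c1C(=O)O | intermediate
4 | methyl 2,4-dihydroxy-6-methoxy-3-methylbenzoate | COC(=O)c1c(O)c(C)c(O)cc1OC | intermediate
5 | methyl 2,4-dihydroxy-5-iodo-6-methoxy-3-methylbenzoate | COC(=O)c1c(O)c(C)c(O)c(I)c1OC | intermediate
6 | benzaldehyde | O=Cc1ccccc1 | starting material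
7 | 3-hydroxy-3-methylbutan-2-one | CC(=O)C(C)(C)O | starting material
8 | (E)-4-hydroxy-4-methyl-1-phenylpent-1-en-3-one | CC(C)(O)C(=O)/C=C/c1ccccc1 | intermediate
9 | myrcene (7-methyl-3-methylideneocta-1,6-diene) | CC(C)=CCCC(=C)C=C | starting material
10 | 2-hydroxy-2-methyl-1-[(1R,6R)-4-(4-methylpent-3-en-1-yl)-6-phenylcyclohex-3-en-1-yl]propan-1-one | CC(C)(O)C(=O)[C@@H]1CC=C(CCC=C(C)C)C[C@H]1c1ccccc1 | intermediate
11 | (1R,6R)-4-(4-methylpent-3-en-1-yl)-6-phenylcyclohex-3-ene-1-carboxylic acid | OC(=O)[C@@H]1CC=C(CCC=C(C)C)C[C@H]1c1ccccc1 | intermediate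
12 | methyl 2-hydroxy-5-iodo-6-methoxy-3-methyl-4-{[(1R,6R)-4-(4-methylpent-3-en-1-yl)-6-phenylcyclohex-3-ene-1-carbonyl]oxy}benzoate | COC(=O)c1c(O)c(C)c(OC(=O)[C@@H]2CC=C(CCC=C(C)C)C[C@H]2c2ccccc2)c(I)c1OC | intermediate
13 | sodium C2-phenoxide of 12 | COC(=O)c1c([O-])c(C)c(OC(=O)[C@@H]2CC=C(CCC=C(C)C)C[C@H]2c2ccccc2)c(I)c1OC.[Na+] | intermediate
14 | C5 aryllithium (sodium C2-phenoxide) from 13 | COC(=O)c1c([O-])c(C)c(OC(=O)[C@@H]2CC=C(CCC=C(C)C)C[C@H]2c2ccccc2)c([Li])c1OC.[Na+] | intermediate
15 | methyl 2,4-dihydroxy-6-methoxy-3-methyl-5-[(1R,6R)-4-(4-methylpent-3-en-1-yl)-6-phenylcyclohex-3-ene-1-carbonyl]benzoate | COC(=O)c1c(O)c(C)c(O)c(C(=O)[C@@H]2CC=C(CCC=C(C)C)C[C@H]2c2ccccc2)c1OC | target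

**Step count**

Total steps: 9. Longest linear sequence: 6 (steps 1, 2, 3, 4, 8, 9); the acid branch (steps 5, 6, 7) joins at step 8.

**Steps most likely to fail**

Step 9. The aryllithium may be protonated before the acyl group has moved (loss of iodine without migration), the alkyllithium may add to an ester carbonyl, or the aryl ester may lose a ketene by enolisation. The fallback joins the halves intermolecularly with protected phenols; it sets out from iodide 5 and ketol 10 and returns at target 15.
- Iodide 5 would be converted with NaH and MOMCl into methyl 5-iodo-6-methoxy-2,4-bis(methoxymethoxy)-3-methylbenzoate F1.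
- Ketol 10 would be reduced with NaBH4 to 2-methyl-1-[(1R,6R)-4-(4-methylpent-3-en-1-yl)-6-phenylcyclohex-3-en-1-yl]propane-1,2-diol F2 and cleaved with NaIO4 to (1R,6R)-4-(4-methylpent-3-en-1-yl)-6-phenylcyclohex-3-ene-1-carbaldehyde F3.
- Iodine–magnesium exchange on F1 (i-PrMgCl·LiCl, THF, −20 °C, tolerant of the methyl ester) and addition to F3 should give methyl 5-{hydroxy[(1R,6R)-4-(4-methylpent-3-en-1-yl)-6-phenylcyclohex-3-en-1-yl]methyl}-6-methoxy-2,4-bis(methoxymethoxy)-3-methylbenzoate F4, as carbinol epimers of no consequence.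
- Dess–Martin oxidation should give methyl 6-methoxy-2,4-bis(methoxymethoxy)-3-methyl-5-[(1R,6R)-4-(4-methylpent-3-en-1-yl)-6-phenylcyclohex-3-ene-1-carbonyl]benzoate F5, and HCl in MeOH at 40 °C should remove both acetals to give 15.

Step 6. The β-phenyl enone may be too poor a dienophile for an unactivated diene at a temperature where the copper complex still controls the face, or the Lewis acid may oligomerise the diene. The fallback replaces catalytic induction by an uncatalysed cycloaddition and separation of covalent diastereomers; it sets out from enone 8 and myrcene 9 and returns at acid 11.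
- Heating 8 with 9 (toluene, 140 °C, sealed tube, BHT) should give racemic trans-2-hydroxy-2-methyl-1-[4-(4-methylpent-3-en-1-yl)-6-phenylcyclohex-3-en-1-yl]propan-1-one F6, freed from its regioisomer by chromatography.
- NaIO4 cleavage should give racemic trans-4-(4-methylpent-3-en-1-yl)-6-phenylcyclohex-3-ene-1-carboxylic acid F7.
- Acylation of lithiated (S)-4-benzyloxazolidin-2-one with the pivaloyl mixed anhydride of F7 should give two imides that are separated by chromatography or crystallisation, one being (S)-4-benzyl-3-[(1R,6R)-4-(4-methylpent-3-en-1-yl)-6-phenylcyclohex-3-ene-1-carbonyl]oxazolidin-2-one F8.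
- LiOH/H2O2 on F8 should release 11.

Step 1. Etherification may run on to the dimethyl ether, or may not discriminate fully between the C5 oxygen and the two oxygens next to the methyl group. The fallback fixes the regiochemistry by chelation and a temporary benzyl ether; it sets out from triol 1 and returns at ester 4.
- Kolbe–Schmitt carboxylation of 1 should give 2,4,6-trihydroxy-3-methylbenzoic acid F9, and MeI/NaHCO3 its ester methyl 2,4,6-trihydroxy-3-methylbenzoate F10.
- The only non-chelated hydroxyl would be benzylated (BnBr, 1.0 equiv, K2CO3, acetone) to methyl 4-(benzyloxy)-2,6-dihydroxy-3-methylbenzoate F11.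
- The less hindered of the two chelated hydroxyls would be methylated (MeI, K2CO3, DMF) to methyl 4-(benzyloxy)-2-hydroxy-6-methoxy-3-methylbenzoate F12.
- Hydrogenolysis (H2, Pd/C, EtOAc) should give 4.

**Further compounds**

F1 | step 9 | methyl 5-iodo-6-methoxy-2,4-bis(methoxymethoxy)-3-methylbenzoate | COCOc1c(C)c(OCOC)c(I)c(OC)c1C(=O)OC
F2 | step 9 | 2-methyl-1-[(1R,6R)-4-(4-methylpent-3-en-1-yl)-6-phenylcyclohex-3-en-1-yl]propane-1,2-diol (carbinol epimers) | CC(C)(O)C(O)[C@@H]1CC=C(CCC=C(C)C)C[C@H]1c1ccccc1
F3 | step 9 | (1R,6R)-4-(4-methylpent-3-en-1-yl)-6-phenylcyclohex-3-ene-1-carbaldehyde | O=C[C@@H]1CC=C(CCC=C(C)C)C[C@H]1c1ccccc1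
F4 | step 9 | methyl 5-{hydroxy[(1R,6R)-4-(4-methylpent-3-en-1-yl)-6-phenylcyclohex-3-en-1-yl]methyl}-6-methoxy-2,4-bis(methoxymethoxy)-3-methylbenzoate (carbinol epimers) | COCOc1c(C)c(OCOC)c(C(O)[C@@H]2CC=C(CCC=C(C)C)C[C@H]2c2ccccc2)c(OC)c1C(=O)OC
F5 | step 9 | methyl 6-methoxy-2,4-bis(methoxymethoxy)-3-methyl-5-[(1R,6R)-4-(4-methylpent-3-en-1-yl)-6-phenylcyclohex-3-ene-1-carbonyl]benzoate | COCOc1c(C)c(OCOC)c(C(=O)[C@@H]2CC=C(CCC=C(C)C)C[C@H]2c2ccccc2)c(OC)c1C(=O)OC
F6 | step 6 | racemic trans-2-hydroxy-2-methyl-1-[4-(4-methylpent-3-en-1-yl)-6-phenylcyclohex-3-en-1-yl]propan-1-one (both enantiomers) | CC(C)(O)C(=O)[C@@H]1CC=C(CCC=C(C)C)C[C@H]1c1ccccc1.CC(C)(O)C(=O)[C@H]1CC=C(CCC=C(C)C)C[C@@H]1c1ccccc1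
F7 | step 6 | racemic trans-4-(4-methylpent-3-en-1-yl)-6-phenylcyclohex-3-ene-1-carboxylic acid (both enantiomers) | OC(=O)[C@@H]1CC=C(CCC=C(C)C)C[C@H]1c1ccccc1.OC(=O)[C@H]1CC=C(CCC=C(C)C)C[C@@H]1c1ccccc1
F8 | step 6 | (S)-4-benzyl-3-[(1R,6R)-4-(4-methylpent-3-en-1-yl)-6-phenylcyclohex-3-ene-1-carbonyl]oxazolidin-2-one | O=C1OC[C@H](Cc2ccccc2)N1C(=O)[C@@H]1CC=C(CCC=C(C)C)C[C@H]1c1ccccc1
F9 | step 1 | 2,4,6-trihydroxy-3-methylbenzoic acid | Cc1c(O)cc(O)c(C(=O)O)c1O
F10 | step 1 | methyl 2,4,6-trihydroxy-3-methylbenzoate | COC(=O)c1c(O)cc(O)c(C)c1O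
F11 | step 1 | methyl 4-(benzyloxy)-2,6-dihydroxy-3-methylbenzoate | COC(=O)c1c(O)cc(OCc2ccccc2)c(C)c1O
F12 | step 1 | methyl 4-(benzyloxy)-2-hydroxy-6-methoxy-3-methylbenzoate | COC(=O)c1c(OC)cc(OCc2ccccc2)c(C)c1O
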